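## Retrosynthetic overview
1. Target 5 is the formal water adduct of andrographolide 1 across the C12=C13 alkylidene bond. The one strategic disconnection is therefore the C12–O bond, together with C13–H. Oxygen goes on the alkene face anti to the 14-OH and hydrogen on the face syn to it (net anti-hydration).
2. The C12–O bond is made with retention from a C12–B bond in the same flask. C12 and C13 are both set in the preceding copper-catalysed borylation/protonation of the alkylidene lactone.
3. The 3,19-diol is carried as an acetonide (on in step 1, off in step 3). This lets the key step run in THF and lets the diastereomers be separated on silica before the polar tetraol stage.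
4. Ring order: rings A and B (decalin) and the lactone ring C come intact from 1, together with C3, C4, C5, C9, C10 and C14. No ring of the target is built. Only the temporary dioxane ring is closed and reopened.

Assumption: labdane numbering is used (C12 side-chain CH, C13 lactone α-carbon, C14 lactone carbinol, C8(17) exocyclic methylene), and the ligand enantiomer taken is whichever one is matched to Si-face attack at C12, to be confirmed against its mirror image in the first run.

## Route

Step 1
Reactants: 1 andrographolide (12E,14S; bulk extract product, single enantiomer)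
Product: 2 3,19-O-isopropylideneandrographolide
Conditions: Me2C(OMe)2 (4 equiv), pyridinium p-toluenesulfonate (0.1 equiv), toluene/DMSO 9:1, 80 °C, 1 h
Reagents that add atoms: 2,2-dimethoxypropane, COC(C)(C)OC
Why: Acid-catalysed transketalisation (acetonide protection): the 3-OH/19-OH 1,3-diol closes a chair 1,3-dioxane much faster than the lone allylic 14-OH reacts, no stereocentre is touched, and 2 is soluble in THF and easy to chromatograph.

Step 2
Reactants: 2 3,19-O-isopropylideneandrographolide
Product: 4 (12S,13S,14S)-3,19-O-isopropylidene derivative of the target, via C12 pinacol boronate 3 (not isolated)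
Conditions: CuCl (5 mol %), NaOtBu (10 mol %), 1-[2-(diphenylphosphino)ferrocenyl]ethyldicyclohexylphosphine (Josiphos of the matched hand, 6 mol %), B2pin2 (1.3 equiv), MeOH (4 equiv), THF, 0 °C to rt, 12 h; then pH 7.4 NaH2PO4/Na2HPO4 buffer, 30% aq H2O2 (10 equiv), 0 °C to rt, 3 h
Reagents that add atoms: bis(pinacolato)diboron, CC1(C)OB(OC1(C)C)B1OC(C)(C)C(C)(C)O1 (Bpin of 3); hydrogen peroxide, OO (O12 of 4)
Why: Proposed new method: net anti-hydration of a free-hydroxyl Morita–Baylis–Hillman-type alkylidene lactone by ligand-controlled conjugate borylation, hydroxyl-relayed protonation and in-flask B-to-O exchange; LCu–Bpin (monovalent copper, from CuCl, NaOtBu and B2pin2) adds syn across C12=C13 with boron on the Si face of C12, the face anti to the 14-OH, because copper must dock on C13 directly next to C14 and the ligand quadrants reinforce that choice; the O-bound copper enolate is then protonated at C13 by methanol hydrogen-bonded to the 14-OH, anti to the aligned bulky C12–B bond, giving the trans (also thermodynamically preferred) 13S lactone faster than it can expel hydroxide, a far poorer leaving group than the acetates and carbonates that give SN2′ allylboronates, while excess MeOH keeps O14 from being borylated; hydroperoxide at pH 7.4 then attacks boron and the 1,2-shift of C12 from B to O forms the C12–O bond with retention (12S), without the base that would trigger E1cB loss of either β-hydroxyl, and the unactivated 8(17)-alkene and the acetonide are inert throughout; the closest known reaction type is the copper-catalysed asymmetric β-borylation of simple acyclic enoates followed by oxidation, which has not been shown on trisubstituted α-alkylidene-β-hydroxy lactones or with control of both new centres.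

Step 3
Reactants: 4 (12S,13S,14S)-3,19-O-isopropylidene derivative of the target
Product: 5 target
Conditions: AcOH/H2O 7:3, rt, 1 h
Reagents that add atoms: none
Why: Acid-catalysed acetal hydrolysis: the weak acid at room temperature cleaves the dioxane but does not protonate the 8(17)-alkene, enolise C13 or dehydrate the β-hydroxy lactone, so no stereocentre is touched.

## Compound list
1 | andrographolide, (3E,4S)-4-hydroxy-3-{2-[(1R,4aS,5R,6R,8aS)-6-hydroxy-5-(hydroxymethyl)-5,8a-dimethyl-2-methylidenedecahydronaphthalen-1-yl]ethylidene}oxolan-2-one | C=C1CC[C@@H]2[C@](C)(CO)[C@H](O)CC[C@@]2(C)[C@@H]1C/C=C1/C(=O)OC[C@H]1O | starting material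
2 | 3,19-O-isopropylideneandrographolide (12E,14S; free 14-OH) | C=C1CC[C@@H]2[C@]3(C)COC(C)(C)O[C@@H]3CC[C@@]2(C)[C@@H]1C/C=C1/C(=O)OC[C@H]1O | intermediate
3 | (12S,13S,14S)-12-(4,4,5,5-tetramethyl-1,3,2-dioxaborolan-2-yl)-12,13-dihydro-3,19-O-isopropylideneandrographolide (side chain trans to 14-OH on the lactone; not isolated) | C=C1CC[C@@H]2[C@]3(C)COC(C)(C)O[C@@H]3CC[C@@]2(C)[C@@H]1C[C@H](B1OC(C)(C)C(C)(C)O1)[C@@H]1C(=O)OC[C@H]1O | intermediate
4 | (12S,13S,14S)-3,19-O-isopropylidene derivative of the target | C=C1CC[C@@H]2[C@]3(C)COC(C)(C)O[C@@H]3CC[C@@]2(C)[C@@H]1C[C@H](O)[C@@H]1C(=O)OC[C@H]1O | intermediate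
5 | (3S,4S)-4-hydroxy-3-{(1S)-1-hydroxy-2-[(1R,4aS,5R,6R,8aS)-6-hydroxy-5-(hydroxymethyl)-5,8a-dimethyl-2-methylidenedecahydronaphthalen-1-yl]ethyl}oxolan-2-one | C=C1CC[C@@H]2[C@](C)(CO)[C@H](O)CC[C@@]2(C)[C@@H]1C[C@H](O)[C@@H]1C(=O)OC[C@H]1O | target

## Step count and risks
Total step count: 3. Longest linear sequence: 3 (1 → 2 → 4 → 5).

(a) Step 2, the proposed new step, is the most likely to fail.
- **Risks:** the copper enolate may lose the C14 oxygen in an SN2′ sense and give a 12-boryl-14-deoxy butenolide. The facial sense at C12 or the protonation at C13 may also be poor.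
- **Fallback (known chemistry):** it sets out from 2 and still forms the C12–O bond directly.
  - Weitz–Scheffer nucleophilic epoxidation (tBuOOH in decane, DBU, CH2Cl2, 0 °C) gives the spiro-epoxy lactone 12,13-epoxy-3,19-O-isopropylideneandrographolide F1. Peroxide attack and ring closure occur on the face anti to the 14-OH, and any other-face epoxide is removed on silica.
  - Reductive cleavage of the Cα–O bond of this α,β-epoxy lactone with SmI2 (2.5 equiv, THF/MeOH, −78 °C) follows. Protonation of the samarium enolate to the trans lactone comes back to the route at 4.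

(b) Step 3 is next.
- **Risks:** the acid may add the new 12-OH to the protonated 8(17)-alkene (8,12-ether, as in the isoandrographolide series), or it may dehydrate the β-hydroxy lactone.
- **Fallback:** it replaces the acid-labile mask by a fluoride-labile one and sets out from 1.
  - tBu2Si(OTf)2 (1.05 equiv) and 2,6-lutidine in CH2Cl2/DMF at 0 °C give 3,19-O-(di-tert-butylsilylene)andrographolide F2.
  - The conditions of step 2 take it through the silylene-protected C12 pinacol boronate F3, which is not isolated, to the silylene-protected 12S-alcohol F4.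
  - HF·pyridine in THF/pyridine at 0 °C then comes back to the route at 5.

(c) Step 1 is the least risky of the three.
- **Risks:** heat and acid can dehydrate 1 to 14-deoxy-11,12-didehydroandrographolide or put a mixed ketal on O14.
- **Fallback:** it uses a neutral, traceless mask and sets out from 1.
  - PhB(OH)2 (1.05 equiv) and MgSO4 in THF at rt give andrographolide 3,19-phenylboronate F5.
  - The borylation conditions of step 2 give the bis-boron adduct 12-Bpin-12,13-dihydroandrographolide 3,19-phenylboronate F6, which is not isolated.
  - The buffered H2O2 stage oxidises both C–B bonds and frees the diol, so this path skips 2 to 4 and comes back to the route at 5. Isolation is then by reverse-phase chromatography.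

## Further compounds
F1 | step 2 | 12,13-epoxy-3,19-O-isopropylideneandrographolide, oxirane oxygen anti to the 14-OH (12S,13R,14R) | C=C1CC[C@@H]2[C@]3(C)COC(C)(C)O[C@@H]3CC[C@@]2(C)[C@@H]1C[C@@H]1O[C@@]12C(=O)OC[C@H]2O
F2 | step 3 | 3,19-O-(di-tert-butylsilylene)andrographolide (12E,14S) | C=C1CC[C@@H]2[C@]3(C)CO[Si](C(C)(C)C)(C(C)(C)C)O[C@@H]3CC[C@@]2(C)[C@@H]1C/C=C1/C(=O)OC[C@H]1O
F3 | step 3 | (12S,13S,14S)-12-(pinacolatoboryl)-12,13-dihydro-3,19-O-(di-tert-butylsilylene)andrographolide | C=C1CC[C@@H]2[C@]3(C)CO[Si](C(C)(C)C)(C(C)(C)C)O[C@@H]3CC[C@@]2(C)[C@@H]1C[C@H](B1OC(C)(C)C(C)(C)O1)[C@@H]1C(=O)OC[C@H]1O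
F4 | step 3 | (12S,13S,14S)-3,19-O-(di-tert-butylsilylene) derivative of the target | C=C1CC[C@@H]2[C@]3(C)CO[Si](C(C)(C)C)(C(C)(C)C)O[C@@H]3CC[C@@]2(C)[C@@H]1C[C@H](O)[C@@H]1C(=O)OC[C@H]1O
F5 | step 1 | andrographolide 3,19-phenylboronate (12E,14S) | C=C1CC[C@@H]2[C@]3(C)COB(c4ccccc4)O[C@@H]3CC[C@@]2(C)[C@@H]1C/C=C1/C(=O)OC[C@H]1O
F6 | step 1 | (12S,13S,14S)-12-(pinacolatoboryl)-12,13-dihydroandrographolide 3,19-phenylboronate | C=C1CC[C@@H]2[C@]3(C)COB(c4ccccc4)O[C@@H]3CC[C@@]2(C)[C@@H]1C[C@H](B1OC(C)(C)C(C)(C)O1)[C@@H]1C(=O)OC[C@H]1O
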